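**Retrosynthetic overview**

- The target is a head-to-tail trimer of 1,2,3,5-tetraoxygenated benzene rings. Each bridge O sits on the O,O-flanked carbon of one ring (C1 of ring A, the 2,4,6-trihydroxyphenoxy ring; C1 of the central ring B) and on the H,H-flanked carbon para to an oxygen of the next ring (C4 of ring B; C5 of the pyrogallol ring C).
- Both bridges are cut at that H,H-flanked carbon, O–C4(B) and O–C5(C). Each such carbon is delivered as the carbene carbon of the same p-quinone diazide, 4-diazo-2,6-dimethoxycyclohexa-2,5-dienone, whose C=O becomes the para oxygen.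
- O–H insertion aromatises the dienone and so exposes a new 2,6-dimethoxyphenol O–H, which is the nucleophile of the next round: 2,4,6-trimethoxyphenol (ring A) → A–B → A–B–C, with no halide, protecting-group or oxidation-state change between rounds.
- No ring is closed (all three benzene rings enter intact); the monomer comes from syringol in three steps, and one sevenfold O-demethylation ends the route.

Key step: step 5

Remark: the target has no stereocentre and no configurationally stable axis (the rings are joined by freely rotating ether oxygens), so it is achiral and the SMILES defines a single compound; 2,6-dimethoxyphenol and 2,4,6-trimethoxyphenol are taken as catalogue chemicals.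

**Route**

Step 1
Reactants: 1 2,6-dimethoxyphenol (syringol)
Product: 2 2,6-dimethoxy-4-nitrosophenol (in equilibrium with its tautomer 2,6-dimethoxy-1,4-benzoquinone 4-oxime)
Conditions: NaNO2 (1.1 equiv), AcOH/H2O, 0 °C
Reagents that add atoms: sodium nitrite, [Na+].[O-]N=O
Why: Electrophilic C-nitrosation of a phenol by NO+; both ortho positions carry OMe, so only the para carbon C4 can be attacked.

Step 2
Reactants: 2 2,6-dimethoxy-4-nitrosophenol
Product: 3 4-amino-2,6-dimethoxyphenol hydrochloride
Conditions: H2 (1 atm), 10% Pd/C, HCl (1.1 equiv), MeOH, rt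
Reagents that add atoms: hydrogen chloride, Cl
Why: Catalytic hydrogenation of a nitrosoarene (quinone oxime) to the aniline; the acid traps the oxidation-prone p-aminophenol as its salt and the aryl methyl ethers are inert.

Step 3
Reactants: 3 4-amino-2,6-dimethoxyphenol hydrochloride
Product: 5 4-diazo-2,6-dimethoxycyclohexa-2,5-dien-1-one (p-quinone diazide), via 4-hydroxy-3,5-dimethoxybenzenediazonium chloride 4 (not isolated)
Conditions: NaNO2, 2 M aq HCl, −5 to 0 °C; then NaHCO3 to pH 7, CH2Cl2 extraction, dark
Reagents that add atoms: sodium nitrite, [Na+].[O-]N=O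
Why: Diazotisation of a p-aminophenol; the p-hydroxyarenediazonium ion is acidic and loses its phenolic proton on neutralisation to give the neutral p-quinone diazide (classical preparation of diazo oxides).

Step 4
Reactants: 5 4-diazo-2,6-dimethoxycyclohexa-2,5-dien-1-one; 6 2,4,6-trimethoxyphenol
Product: 7 2,6-dimethoxy-4-(2,4,6-trimethoxyphenoxy)phenol
Conditions: Rh2(esp)2 (1 mol%), 6 (3 equiv), 5 added over 6 h, 4 Å MS, CH2Cl2, 40 °C, dark
Reagents that add atoms: none
Why: Proposed new method: Rh(II) converts 5 with loss of N2 into an electrophilic quinoid carbene whose C4 is attacked by the hindered phenolic O of 6, and the resulting oxonium ylide aromatises by proton transfer to the diaryl ether phenol 7; the closest known reaction types are Rh(II)-catalysed O–H insertion of α-diazocarbonyl compounds into phenols and the self-condensation of p-quinone diazides to poly(1,4-phenylene ethers), and excess 6 with slow addition of 5 should suppress a second insertion.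

Step 5
Reactants: 5 4-diazo-2,6-dimethoxycyclohexa-2,5-dien-1-one; 7 2,6-dimethoxy-4-(2,4,6-trimethoxyphenoxy)phenol
Product: 8 4-[2,6-dimethoxy-4-(2,4,6-trimethoxyphenoxy)phenoxy]-2,6-dimethoxyphenol
Conditions: Rh2(esp)2 (2 mol%), 7 (2 equiv, excess recovered), 5 added over 8 h, 4 Å MS, CH2Cl2, 40 °C, dark
Reagents that add atoms: none
Why: Proposed new method: Rh(II) extrudes N2 from 5 to give a Rh-bound 3,5-dimethoxy-4-oxocyclohexa-2,5-dienylidene whose carbene carbon (the later C5 of ring C) is strongly electrophilic; the phenolic O on C1 of ring B in 7 adds to it to form an oxonium ylide in which the former dienone is already a phenolate, and loss of Rh with proton transfer gives the diaryl ether 8, driven by N2 loss and aromatisation. The closest known reaction types are Rh(II)-catalysed O–H insertion of α-diazocarbonyl compounds into phenols, carbene transfer from p-quinone diazides (arene C–H arylation, cyclopropanation, photochemical O–H insertion into alcohols) and the self-condensation of p-quinone diazides to poly(1,4-phenylene ethers), which forms this same C4–O aryl ether bond. No ring is closed and no stereocentre is formed. The step needs O–H insertion over attack of the carbene on the electron-rich ring C–H positions of 7 and over self-condensation of 5; ylide formation at the oxygen lone pair under Rh(II) carboxylate catalysis and a low stationary concentration of 5 should secure this, and the site on the electrophile is fixed because only C4 of 5 carries the diazo group. It also needs mono-insertion although 8 again carries a 2,6-dimethoxyphenol O–H; keeping 7 in excess and adding 5 slowly means that 5 and 8 never accumulate together.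

Step 6
Reactants: 8 4-[2,6-dimethoxy-4-(2,4,6-trimethoxyphenoxy)phenoxy]-2,6-dimethoxyphenol
Product: 9 5-[2,6-dihydroxy-4-(2,4,6-trihydroxyphenoxy)phenoxy]benzene-1,2,3-triol (target)
Conditions: BBr3 (14 equiv), CH2Cl2, −78 °C to rt; H2O, 0 °C; EtOAc extraction and reversed-phase chromatography under argon
Reagents that add atoms: none
Why: Lewis-acid ether cleavage: BBr3 coordinates each methoxy oxygen and bromide attacks the methyl carbon by SN2, whereas the two diaryl ether oxygens carry only sp2 carbons and cannot be cleaved this way.

**Compound list**

1 | 2,6-dimethoxyphenol (syringol) | COc1cccc(OC)c1O | starting material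
2 | 2,6-dimethoxy-4-nitrosophenol (tautomer: 2,6-dimethoxy-1,4-benzoquinone 4-oxime) | COc1cc(N=O)cc(OC)c1O | intermediate
3 | 4-amino-2,6-dimethoxyphenol hydrochloride | COc1cc(N)cc(OC)c1O.Cl | intermediate
4 | 4-hydroxy-3,5-dimethoxybenzenediazonium chloride | COc1cc([N+]#N)cc(OC)c1O.[Cl-] | intermediate (not isolated)
5 | 4-diazo-2,6-dimethoxycyclohexa-2,5-dien-1-one | COC1=CC(=[N+]=[N-])C=C(OC)C1=O | intermediate
6 | 2,4,6-trimethoxyphenol | COc1cc(OC)c(O)c(OC)c1 | starting material
7 | 2,6-dimethoxy-4-(2,4,6-trimethoxyphenoxy)phenol | COc1cc(OC)c(Oc2cc(OC)c(O)c(OC)c2)c(OC)c1 | intermediate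
8 | 4-[2,6-dimethoxy-4-(2,4,6-trimethoxyphenoxy)phenoxy]-2,6-dimethoxyphenol | COc1cc(OC)c(Oc2cc(OC)c(Oc3cc(OC)c(O)c(OC)c3)c(OC)c2)c(OC)c1 | intermediate
9 | 5-[2,6-dihydroxy-4-(2,4,6-trihydroxyphenoxy)phenoxy]benzene-1,2,3-triol | Oc1cc(O)c(Oc2cc(O)c(Oc3cc(O)c(O)c(O)c3)c(O)c2)c(O)c1 | target

**Step count**

Total step count: 6. Longest linear sequence: 6 steps (1 → 2 → 3 → 5 → 7 → 8 → 9; compound 6 is purchased and 5 is used in steps 4 and 5).

**Steps most likely to fail**

Step 4 (Proposed new method). The carbene may be consumed by self-condensation of 5 to oligo(phenylene ethers), by arylation of the activated ring carbons C3/C5 of 6, or by a second insertion into the newly formed phenol, so that the hindered O–H of 6 is not arylated cleanly. The fallback sets out from 6 and uses a copper-catalysed Ullmann ether coupling. Commercial 4-bromo-2,6-dimethoxyphenol is benzylated (BnBr, K2CO3, DMF) to 2-(benzyloxy)-5-bromo-1,3-dimethoxybenzene F1. F1 is coupled with 6 (CuI, N,N-dimethylglycine, Cs2CO3, dioxane, 100 °C) to 2-(benzyloxy)-1,3-dimethoxy-5-(2,4,6-trimethoxyphenoxy)benzene F2. Hydrogenolysis of the benzyl ether (H2, Pd/C, EtOAc) then comes back to the route at 7.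

Step 5 (Proposed new method, key step). The same competing processes apply, now with the more valuable dimer 7, together with over-insertion into the O–H of 8 that would lead to a tetramer. The fallback sets out from 7, which is coupled with commercial 5-iodo-1,2,3-trimethoxybenzene under Ullmann conditions (CuI, picolinic acid, K3PO4, DMSO, 100 °C) to 5-[2,6-dimethoxy-4-(2,4,6-trimethoxyphenoxy)phenoxy]-1,2,3-trimethoxybenzene F3. Eightfold demethylation of F3 with BBr3 under the conditions of step 6 comes back to the route at 9.

Step 6. Cleavage of the seven methyl ethers may stop at partially methylated stages, and the pyrogallol ring C may be oxidised by air during aqueous work-up and chromatography of the very polar product. The fallback sets out from 8 and replaces direct isolation by a derivatise–purify–release sequence. After BBr3 treatment and methanol quench, the crude polyphenol is peracetylated (Ac2O, pyridine, DMAP) to 5-[2,6-diacetoxy-4-(2,4,6-triacetoxyphenoxy)phenoxy]benzene-1,2,3-triyl triacetate F4. F4 is air-stable and can be purified on silica, where incompletely demethylated material is separated. Acid-catalysed methanolysis (AcCl in dry MeOH, rt, argon) and evaporation then come back to the route at 9 without exposing phenolates to air.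

Further compounds
F1 | step 4 | 2-(benzyloxy)-5-bromo-1,3-dimethoxybenzene | COc1cc(Br)cc(OC)c1OCc1ccccc1
F2 | step 4 | 2-(benzyloxy)-1,3-dimethoxy-5-(2,4,6-trimethoxyphenoxy)benzene | COc1cc(OC)c(Oc2cc(OC)c(OCc3ccccc3)c(OC)c2)c(OC)c1
F3 | step 5 | 5-[2,6-dimethoxy-4-(2,4,6-trimethoxyphenoxy)phenoxy]-1,2,3-trimethoxybenzene | COc1cc(OC)c(Oc2cc(OC)c(Oc3cc(OC)c(OC)c(OC)c3)c(OC)c2)c(OC)c1
F4 | step 6 | 5-[2,6-diacetoxy-4-(2,4,6-triacetoxyphenoxy)phenoxy]benzene-1,2,3-triyl triacetate | CC(=O)Oc1cc(OC(C)=O)c(Oc2cc(OC(C)=O)c(Oc3cc(OC(C)=O)c(OC(C)=O)c(OC(C)=O)c3)c(OC(C)=O)c2)c(OC(C)=O)c1
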